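The numbers in the tables were computed with made-up constants.

Late on, at 25.0 h, the noon run has 31.1 % of its charge in chains and the summer run 55.9 %. Yet summer's charge was 1.50 times noon's, and a step first order in free monomer, at a fixed rate constant, gives both the same percentage.

| setting | noon | summer | cedar | alder |
|---|---|---|---|---|
| free monomer | 0.20 M (fed, over 20 h) | 0.30 M (fed, over 20 h) | 0.40 M | 0.40 M (fed, over 20 h) |
| transfer agent | 4 mM | 4 mM | 4.00 mM | 4.00 mM |
| initiator | 2.5 mol% | 2.5 mol% | 2.5 mol% | 2.5 mol% |
| remark | run made earlier; the fed solution adds 1.0 times the starting volume | run made earlier; the fed solution adds 1.0 times the starting volume | everything together at the start, the whole solution of free monomer included, so that from the start the volume is larger by 1.0 times the starting volume | the fed solution adds 1.0 times the starting volume |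
| time |  |  | 20 h | 20 h |

- noon (time / h: monomer in chains / %, free monomer / %): 2.00: 0, 9.7; 3.00: 0, 14.3; 4.00: 0.3, 20.5; 6.00: 2.2, 29.4; 10.0: 4.1, 45.7; 15.0: 11.4, 63.6; 25.0: 31.1, 69.2
- summer (time / h: monomer in chains / %, free monomer / %): 2.00: 0, 9.9; 3.00: 1.2, 14.8; 4.00: 0.1, 19.0; 6.00: 2.4, 27.6; 10.0: 8.5, 42.0; 15.0: 21.5, 53.1; 25.0: 55.9, 45.1

(scatter of a reading: 0.5 percentage points)

- which one finishes higher in amount of monomer in chains, in percent of the free monomer charged ("neither" within 2 percentage points) (cedar / alder / neither)
- amount of monomer in chains at the end, in percent of the free monomer charged, cedar
- amount of monomer in chains at the end, in percent of the free monomer charged, alder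

- charges are per starting volume, the dose included; the dosed solution carries all of it
- candidate steps: free monomer + initiator -> living end + monomer in chains; free monomer + living end -> monomer in chains + living end; living end + transfer agent -> dead chain; initiator -> spent initiator
- percentages count the whole charge, also what has not yet gone in

The two numbers go together once we note that initiator is a fixed 2.5 mol% of the charge, so summer holds more of it than noon, while the transfer agent stands at 4 mM in both runs, and that in the candidate steps a living end forms from free monomer and initiator. Both runs start slowly (an induction period), with 0.3 % and 0.1 % in chains at 4.00 h. So we reckon the exposure: [free monomer] summed over time as if nothing had reacted. For a steady feed that doubles the volume, this is charge × dosing time × 0.307 at the end of the feed. For cedar it is [free monomer] from the start × time. We read chains at the end of the feed as the mean of the readings either side.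

noon: exposure 73.6 M·min, chains 21.2 %

summer: exposure 110 M·min, chains 38.7 %

alder: exposure 147 M·min, chains on the same line 56.1 %

cedar: exposure 240 M·min

This exposure at the end of the run is what we carry. Cedar's is larger than alder's, and the line reaches 100 % there, so we give no figure for cedar from it. We commit to cedar above alder, with alder near 56.1 %.

The forecast says cedar, with cedar at 78 % and alder at 50 %, lower than our figure for alder: “Alder starves early, since free monomer is low while initiating.”

The flask gives cedar: cedar 90.5 %, alder 57.1 %.

    free monomer + initiator → living end + monomer in chains (k = 0.720 L mol⁻¹ h⁻¹)
    free monomer + living end → monomer in chains + living end, rate k2*[living end]*[free monomer] (k = 93.0 L mol⁻¹ h⁻¹)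
    living end + transfer agent → dead chain (kL = 160 L mol⁻¹ h⁻¹)
    initiator → spent initiator (k = 0.0100 h⁻¹)

Alder stands 1.00 percentage point above our line. A further flask, like alder but charged 0.68 M of free monomer, with initiator still at 2.5 mol%, has exposure 250 M·min, close to cedar's 240 M·min. It ends with 83.6 % in chains, less than cedar's 90.5 %, and 16.4 % still free monomer.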